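Everything rests on cutting the second dihydrofuran ring (O1–C2–C3–C3a–C7a, fused to central ring D) at O1–C2 and C2–C3. Ring D carries O1 and the benzhydrylic C3 on adjacent carbons, so O1–C7a–C3a–C3 is a latent ortho-quinone methide, released by base from a phenol sulfone that already holds every other ring. A chiral 2,4-dimethoxybenzyl sulfonium ylide delivers C2 with its aryl ring F: conjugate addition, then 5-exo-tet displacement, closes the trans ring in one (4+1) operation under reagent control, which the remote first benzofuran cannot give. The two oxygens flanking C3a on ring D are told apart by chelation-controlled mono-demethylation. The same annulation builds the first benzofuran.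

Key step: step 11

Ring letters: A = 4-hydroxyphenyl of the styryl group; B = benzo ring of the first (styryl-bearing) dihydrobenzofuran; C = 4-hydroxyphenyl on its C2; D = central ring, benzo ring of the second dihydrobenzofuran; E = 3,5-dihydroxyphenyl on its C3; F = 2,4-dihydroxyphenyl on its C2. Both dihydrobenzofurans of the target are trans and (2R,3R).

Assumption: the (1S,4S,5S) antipode of isothiocineole is taken, by analogy with the face selectivity of its benzyl ylides toward aldehydes, to deliver the 2R centres; should step 6 show the opposite sense, the (1R,4R,5R) sulfide is used in steps 5 and 10 with nothing else changed.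

**Step 1**
Reactants: 1 4-bromo-2,6-dimethoxybenzaldehyde; 2 4-methoxystyrene
Product: 3 (E)-2,6-dimethoxy-4-[2-(4-methoxyphenyl)ethenyl]benzaldehyde
Conditions: Pd(OAc)2 (2 mol %), P(o-tol)3, NaOAc, DMF, 110 °C
Reagents that add atoms: none
Why: Mizoroki–Heck arylation of the terminal alkene by an aryl bromide activated by the para formyl group; syn insertion and syn β-hydride elimination should give the E-stilbene.

**Step 2**
Reactants: 3 (E)-2,6-dimethoxy-4-[2-(4-methoxyphenyl)ethenyl]benzaldehyde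
Product: 4 (E)-2-hydroxy-6-methoxy-4-[2-(4-methoxyphenyl)ethenyl]benzaldehyde
Conditions: BCl3 (1.2 equiv), CH2Cl2, −78 → 0 °C; H2O
Reagents that add atoms: none
Why: chelation-controlled mono-demethylation: BCl3 bridges the formyl oxygen and one ortho methoxy group and cleaves only that O–CH3 bond, the resulting boron chelate protecting the second ortho ether and the remote anisole ether being inert at this temperature.

**Step 3**
Reactants: 5 4-bromo-2,6-difluorobenzonitrile
Product: 6 4-bromo-2,6-dimethoxybenzonitrile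
Conditions: NaOMe (2.5 equiv), MeOH/THF, 65 °C
Reagents that add atoms: sodium methoxide, [Na+].[O-]C
Why: double SNAr at the two fluorides ortho to the nitrile, fluoride being displaced far faster than the para bromide.

**Step 4**
Reactants: 4 (E)-2-hydroxy-6-methoxy-4-[2-(4-methoxyphenyl)ethenyl]benzaldehyde; 6 4-bromo-2,6-dimethoxybenzonitrile
Product: 9 4-[{2-hydroxy-6-methoxy-4-[(E)-2-(4-methoxyphenyl)ethenyl]phenyl}(4-methylbenzenesulfonyl)methyl]-2,6-dimethoxybenzonitrile (racemic at the sulfonyl carbon), via arylmagnesium chloride 7 (not isolated), via diaryl carbinol 8 (not isolated)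
Conditions: 6, i-PrMgCl·LiCl, THF, 0 °C; added to 4 pre-treated with NaH (1.0 equiv), THF, 0 °C → rt; aq NH4Cl; crude 8, p-TolSO2H (1.5 equiv, freshly liberated from its sodium salt), MgSO4, CH2Cl2, rt
Reagents that add atoms: p-toluenesulfinic acid, Cc1ccc(S(=O)O)cc1
Why: bromine–magnesium exchange with the turbo-Grignard reagent tolerates the doubly flanked nitrile, 1,2-addition to the aldehyde of the sodium phenoxide gives the ortho-hydroxy diaryl carbinol, and the sulfinic acid ionises this electron-rich carbinol and captures the cation at sulfur to give a bench-stable quinone methide precursor.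

**Step 5**
Reactants: 10 4-methoxybenzyl alcohol; 11 (1S,4S,5S)-isothiocineole [(1S,4S,5S)-4,7,7-trimethyl-6-thiabicyclo[3.2.1]octane]
Product: 12 (1S,4S,5S)-6-(4-methoxybenzyl)-4,7,7-trimethyl-6-thiabicyclo[3.2.1]octan-6-ium tetrafluoroborate
Conditions: HBF4·OEt2 (1.0 equiv), CH2Cl2, 0 °C → rt
Reagents that add atoms: tetrafluoroboric acid, [H+].F[B-](F)(F)F
Why: sulfonium salt formation by SN1 S-alkylation of the sulfide with the 4-methoxybenzyl cation released from the alcohol; alkylation on the less hindered sulfur lone pair should give one sulfur diastereomer.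

**Step 6**
Reactants: 9 the phenol sulfone of step 4; 12 the 4-methoxybenzyl sulfonium tetrafluoroborate
Product: 16 2,6-dimethoxy-4-{(2R,3R)-4-methoxy-2-(4-methoxyphenyl)-6-[(E)-2-(4-methoxyphenyl)ethenyl]-2,3-dihydro-1-benzofuran-3-yl}benzonitrile, via sulfonium ylide 13 (not isolated), via ortho-quinone methide 14 (not isolated), via betaine 15 (not isolated)
Conditions: 12 (1.3 equiv), Cs2CO3 (3 equiv), MeCN/CH2Cl2, −20 °C; slow addition of 9; → rt
Reagents that add atoms: none
Why: Proposed new method: Cs2CO3 forms the phenoxide of 9, which expels sulfinate to give ortho-quinone methide 14, and deprotonates 12 to ylide 13; the ylide carbon adds to the exocyclic carbon and the phenoxide of betaine 15 displaces the sulfide 5-exo-tet with inversion, so C2 is set by the ylide face left open by the bicyclic sulfide and C3 by the anti approach that leads to the trans ring; the closest known reactions are the (4+1) annulation of ortho-quinone methides from 2-(sulfonylalkyl)phenols with carbonyl-stabilised sulfur ylides to trans-2,3-dihydrobenzofurans and the asymmetric epoxidation of aldehydes by isothiocineole benzyl ylides, the untested element being a chiral semistabilised ylide in this annulation.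

**Step 7**
Reactants: 16 the (2R,3R)-dihydrobenzofuranyl benzonitrile of step 6
Product: 17 2,6-dimethoxy-4-{(2R,3R)-4-methoxy-2-(4-methoxyphenyl)-6-[(E)-2-(4-methoxyphenyl)ethenyl]-2,3-dihydro-1-benzofuran-3-yl}benzaldehyde
Conditions: i-Bu2AlH (1.3 equiv), CH2Cl2, −78 → 0 °C; 1 M HCl, 0 °C
Reagents that add atoms: water, O
Why: partial reduction of the nitrile stops at the N-aluminio imine, which is hydrolysed to the aldehyde on work-up; aryl ethers, the stilbene and both stereocentres are inert to the hydride.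

**Step 8**
Reactants: 17 the 2,6-dimethoxybenzaldehyde of step 7
Product: 18 2-hydroxy-6-methoxy-4-{(2R,3R)-4-methoxy-2-(4-methoxyphenyl)-6-[(E)-2-(4-methoxyphenyl)ethenyl]-2,3-dihydro-1-benzofuran-3-yl}benzaldehyde
Conditions: BCl3 (1.2 equiv), CH2Cl2, −78 → −20 °C; H2O
Reagents that add atoms: none
Why: the same chelation-controlled mono-demethylation as in step 2, the formyl group being the strongest Lewis-basic site, so that one equivalent of BCl3 at low temperature should spare the benzylic ether of the first benzofuran, whose trans form is in any case the thermodynamic one.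

**Step 9**
Reactants: 18 the 2-hydroxy-6-methoxybenzaldehyde of step 8; 19 (3,5-dimethoxyphenyl)magnesium bromide
Product: 21 2-[(3,5-dimethoxyphenyl)(4-methylbenzenesulfonyl)methyl]-3-methoxy-5-{(2R,3R)-4-methoxy-2-(4-methoxyphenyl)-6-[(E)-2-(4-methoxyphenyl)ethenyl]-2,3-dihydro-1-benzofuran-3-yl}phenol (both epimers at the sulfonyl carbon), via diaryl carbinol 20 (not isolated)
Conditions: NaH (1.0 equiv), THF, 0 °C; 19 (1.3 equiv), 0 °C → rt; aq NH4Cl; crude 20, p-TolSO2H (1.5 equiv), MgSO4, CH2Cl2, rt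
Reagents that add atoms: p-toluenesulfinic acid, Cc1ccc(S(=O)O)cc1
Why: Grignard 1,2-addition to the aldehyde of the sodium phenoxide followed by sulfinate capture of the ionised ortho-hydroxy diaryl carbinol, as in step 4; the configuration of the new carbon is irrelevant because it becomes trigonal in the next step.

**Step 10**
Reactants: 22 2,4-dimethoxybenzyl alcohol; 11 (1S,4S,5S)-isothiocineole
Product: 23 (1S,4S,5S)-6-(2,4-dimethoxybenzyl)-4,7,7-trimethyl-6-thiabicyclo[3.2.1]octan-6-ium tetrafluoroborate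
Conditions: HBF4·OEt2 (1.0 equiv), 11 (1.2 equiv), CH2Cl2, −20 °C → rt; used fresh
Reagents that add atoms: tetrafluoroboric acid, [H+].F[B-](F)(F)F
Why: SN1 sulfonium salt formation as in step 5, the excess sulfide intercepting the very stabilised 2,4-dimethoxybenzyl cation before it can alkylate another arene.

**Step 11**
Reactants: 21 the phenol sulfone of step 9; 23 the 2,4-dimethoxybenzyl sulfonium tetrafluoroborate
Product: 27 (2R,3R)-2-(2,4-dimethoxyphenyl)-3-(3,5-dimethoxyphenyl)-4-methoxy-6-{(2R,3R)-4-methoxy-2-(4-methoxyphenyl)-6-[(E)-2-(4-methoxyphenyl)ethenyl]-2,3-dihydro-1-benzofuran-3-yl}-2,3-dihydro-1-benzofuran (octamethyl ether of the target), via sulfonium ylide 24 (not isolated), via ortho-quinone methide 25 (not isolated), via betaine 26 (not isolated)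
Conditions: 23 (1.3 equiv), Cs2CO3 (3 equiv), MeCN/CH2Cl2, −20 °C; slow addition of 21; → rt
Reagents that add atoms: none
Why: Proposed new method: Cs2CO3 deprotonates the phenol of 21, which expels sulfinate (E1cB) to give ortho-quinone methide 25 across O1–C7a–C3a–C3, and deprotonates 23 to the semistabilised ylide 24; the ylide carbon adds to the exocyclic C3 to give betaine 26, whose phenoxide O1 displaces the sulfide at C2 with inversion. The closest known reactions are the (4+1) annulation of ortho-quinone methides from 2-(sulfonylalkyl)phenols with carbonyl-stabilised sulfur ylides, which gives trans-2,3-dihydrobenzofurans, and the asymmetric epoxidation of aldehydes by isothiocineole benzyl ylides; untested is the chiral semistabilised ylide on a quinone methide. The dihydrofuran closes 5-exo-tet at C2 (O1–C2 bond) after the intermolecular C2–C3 bond, and with all six benzene rings and the first dihydrofuran already present this closure completes the skeleton. C2 is set by the ylide face left open by the bicyclic sulfide and fixed by the stereospecific SN2 closure; C3 follows from the anti approach that keeps ring F away from ring E, as in the trans-selective epoxidations, and rearomatisation of ring D makes the addition irreversible. The step needs C-alkylation of the ylide by the quinone methide to outrun O-benzylation of the phenoxide by the sulfonium salt, which the strongly electrophilic, aromatising quinone methide and the slow addition of 21 should secure, and it needs reagent control because the first benzofuran is too remote to direct. The methyl ether on the other oxygen flanking C3a leaves O1 as the only phenol, so a single quinone methide and a single ring can form.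

**Step 12**
Reactants: 27 the octamethyl ether
Product: 28 4-[(2R,3R)-3-(3,5-dihydroxyphenyl)-4-hydroxy-6-{(2R,3R)-4-hydroxy-2-(4-hydroxyphenyl)-6-[(E)-2-(4-hydroxyphenyl)ethenyl]-2,3-dihydro-1-benzofuran-3-yl}-2,3-dihydro-1-benzofuran-2-yl]benzene-1,3-diol (target)
Conditions: BBr3 (excess), CH2Cl2, −78 → 0 °C; H2O
Reagents that add atoms: none
Why: exhaustive Lewis-acid demethylation of the eight aryl methyl ethers; reversible ionisation of either benzylic C2–O bond can only return the trans rings because C3 is untouched, and the E-alkene should survive at low temperature.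

**Compound list**
1 | 4-bromo-2,6-dimethoxybenzaldehyde | O=Cc1c(OC)cc(Br)cc1OC | starting material
2 | 4-methoxystyrene | C=Cc1ccc(OC)cc1 | starting material
3 | (E)-2,6-dimethoxy-4-[2-(4-methoxyphenyl)ethenyl]benzaldehyde | O=Cc1c(OC)cc(/C=C/c2ccc(OC)cc2)cc1OC | intermediate
4 | (E)-2-hydroxy-6-methoxy-4-[2-(4-methoxyphenyl)ethenyl]benzaldehyde | O=Cc1c(O)cc(/C=C/c2ccc(OC)cc2)cc1OC | intermediate
5 | 4-bromo-2,6-difluorobenzonitrile | N#Cc1c(F)cc(Br)cc1F | starting material
6 | 4-bromo-2,6-dimethoxybenzonitrile | N#Cc1c(OC)cc(Br)cc1OC | intermediate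
7 | (4-cyano-3,5-dimethoxyphenyl)magnesium chloride (LiCl complex; not isolated) | N#Cc1c(OC)cc([Mg]Cl)cc1OC | intermediate
8 | 4-[hydroxy{2-hydroxy-6-methoxy-4-[(E)-2-(4-methoxyphenyl)ethenyl]phenyl}methyl]-2,6-dimethoxybenzonitrile (racemic; not isolated) | N#Cc1c(OC)cc(C(O)c2c(O)cc(/C=C/c3ccc(OC)cc3)cc2OC)cc1OC | intermediate
9 | 4-[{2-hydroxy-6-methoxy-4-[(E)-2-(4-methoxyphenyl)ethenyl]phenyl}(4-methylbenzenesulfonyl)methyl]-2,6-dimethoxybenzonitrile (racemic) | N#Cc1c(OC)cc(C(c2c(O)cc(/C=C/c3ccc(OC)cc3)cc2OC)S(=O)(=O)c2ccc(C)cc2)cc1OC | intermediate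
10 | 4-methoxybenzyl alcohol | COc1ccc(CO)cc1 | starting material
11 | (1S,4S,5S)-isothiocineole | C[C@H]1CC[C@H]2C[C@@H]1SC2(C)C | starting material
12 | (1S,4S,5S)-6-(4-methoxybenzyl)-4,7,7-trimethyl-6-thiabicyclo[3.2.1]octan-6-ium tetrafluoroborate (sulfur configuration not specified) | C[C@H]1CC[C@H]2C[C@@H]1[S+](Cc1ccc(OC)cc1)C2(C)C.F[B-](F)(F)F | intermediate
13 | 4-methoxybenzylide of the isothiocineole sulfonium (not isolated) | C[C@H]1CC[C@H]2C[C@@H]1[S+]([CH-]c1ccc(OC)cc1)C2(C)C | intermediate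
14 | 4-[{2-methoxy-4-[(E)-2-(4-methoxyphenyl)ethenyl]-6-oxocyclohexa-2,4-dien-1-ylidene}methyl]-2,6-dimethoxybenzonitrile (exocyclic geometry undefined; not isolated) | N#Cc1c(OC)cc(C=C2C(=O)C=C(/C=C/c3ccc(OC)cc3)C=C2OC)cc1OC | intermediate
15 | phenoxide–sulfonium betaine from C-addition of 13 to 14 (not isolated) | C[C@H]1CC[C@H]2C[C@@H]1[S+]([C@H](c1ccc(OC)cc1)[C@H](c1cc(OC)c(C#N)c(OC)c1)c1c([O-])cc(/C=C/c3ccc(OC)cc3)cc1OC)C2(C)C | intermediate
16 | 2,6-dimethoxy-4-{(2R,3R)-4-methoxy-2-(4-methoxyphenyl)-6-[(E)-2-(4-methoxyphenyl)ethenyl]-2,3-dihydro-1-benzofuran-3-yl}benzonitrile | COc1ccc(/C=C/c2cc(OC)c3c(c2)O[C@@H](c2ccc(OC)cc2)[C@@H]3c2cc(OC)c(C#N)c(OC)c2)cc1 | intermediate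
17 | 2,6-dimethoxy-4-{(2R,3R)-4-methoxy-2-(4-methoxyphenyl)-6-[(E)-2-(4-methoxyphenyl)ethenyl]-2,3-dihydro-1-benzofuran-3-yl}benzaldehyde | COc1ccc(/C=C/c2cc(OC)c3c(c2)O[C@@H](c2ccc(OC)cc2)[C@@H]3c2cc(OC)c(C=O)c(OC)c2)cc1 | intermediate
18 | 2-hydroxy-6-methoxy-4-{(2R,3R)-4-methoxy-2-(4-methoxyphenyl)-6-[(E)-2-(4-methoxyphenyl)ethenyl]-2,3-dihydro-1-benzofuran-3-yl}benzaldehyde | COc1ccc(/C=C/c2cc(OC)c3c(c2)O[C@@H](c2ccc(OC)cc2)[C@@H]3c2cc(O)c(C=O)c(OC)c2)cc1 | intermediate
19 | (3,5-dimethoxyphenyl)magnesium bromide (THF solution) | COc1cc(OC)cc([Mg]Br)c1 | starting material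
20 | 2-[(3,5-dimethoxyphenyl)(hydroxy)methyl]-3-methoxy-5-{(2R,3R)-4-methoxy-2-(4-methoxyphenyl)-6-[(E)-2-(4-methoxyphenyl)ethenyl]-2,3-dihydro-1-benzofuran-3-yl}phenol (both carbinol epimers; not isolated) | COc1ccc(/C=C/c2cc(OC)c3c(c2)O[C@@H](c2ccc(OC)cc2)[C@@H]3c2cc(O)c(C(O)c3cc(OC)cc(OC)c3)c(OC)c2)cc1 | intermediate
21 | 2-[(3,5-dimethoxyphenyl)(4-methylbenzenesulfonyl)methyl]-3-methoxy-5-{(2R,3R)-4-methoxy-2-(4-methoxyphenyl)-6-[(E)-2-(4-methoxyphenyl)ethenyl]-2,3-dihydro-1-benzofuran-3-yl}phenol (both epimers at the sulfonyl carbon) | COc1ccc(/C=C/c2cc(OC)c3c(c2)O[C@@H](c2ccc(OC)cc2)[C@@H]3c2cc(O)c(C(c3cc(OC)cc(OC)c3)S(=O)(=O)c3ccc(C)cc3)c(OC)c2)cc1 | intermediate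
22 | 2,4-dimethoxybenzyl alcohol | COc1ccc(CO)c(OC)c1 | starting material
23 | (1S,4S,5S)-6-(2,4-dimethoxybenzyl)-4,7,7-trimethyl-6-thiabicyclo[3.2.1]octan-6-ium tetrafluoroborate (sulfur configuration not specified) | C[C@H]1CC[C@H]2C[C@@H]1[S+](Cc1ccc(OC)cc1OC)C2(C)C.F[B-](F)(F)F | intermediate
24 | 2,4-dimethoxybenzylide of the isothiocineole sulfonium (not isolated) | C[C@H]1CC[C@H]2C[C@@H]1[S+]([CH-]c1ccc(OC)cc1OC)C2(C)C | intermediate
25 | ring D ortho-quinone methide: 6-[(3,5-dimethoxyphenyl)methylidene]-5-methoxy-3-{(2R,3R)-4-methoxy-2-(4-methoxyphenyl)-6-[(E)-2-(4-methoxyphenyl)ethenyl]-2,3-dihydro-1-benzofuran-3-yl}cyclohexa-2,4-dien-1-one (exocyclic geometry undefined; not isolated) | COc1ccc(/C=C/c2cc(OC)c3c(c2)O[C@@H](c2ccc(OC)cc2)[C@@H]3C2=CC(=O)C(=Cc3cc(OC)cc(OC)c3)C(OC)=C2)cc1 | intermediate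
26 | phenoxide–sulfonium betaine from C-addition of 24 to 25 (not isolated) | C[C@H]1CC[C@H]2C[C@@H]1[S+]([C@H](c1ccc(OC)cc1OC)[C@H](c1cc(OC)cc(OC)c1)c1c([O-])cc(cc1OC)[C@@H]1c3c(OC)cc(/C=C/c4ccc(OC)cc4)cc3O[C@H]1c1ccc(OC)cc1)C2(C)C | intermediate
27 | (2R,3R)-2-(2,4-dimethoxyphenyl)-3-(3,5-dimethoxyphenyl)-4-methoxy-6-{(2R,3R)-4-methoxy-2-(4-methoxyphenyl)-6-[(E)-2-(4-methoxyphenyl)ethenyl]-2,3-dihydro-1-benzofuran-3-yl}-2,3-dihydro-1-benzofuran | COc1ccc(/C=C/c2cc(OC)c3c(c2)O[C@@H](c2ccc(OC)cc2)[C@@H]3c2cc(OC)c3c(c2)O[C@@H](c2ccc(OC)cc2OC)[C@@H]3c2cc(OC)cc(OC)c2)cc1 | intermediate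
28 | 4-[(2R,3R)-3-(3,5-dihydroxyphenyl)-4-hydroxy-6-{(2R,3R)-4-hydroxy-2-(4-hydroxyphenyl)-6-[(E)-2-(4-hydroxyphenyl)ethenyl]-2,3-dihydro-1-benzofuran-3-yl}-2,3-dihydro-1-benzofuran-2-yl]benzene-1,3-diol | Oc1ccc(/C=C/c2cc(O)c3c(c2)O[C@@H](c2ccc(O)cc2)[C@@H]3c2cc(O)c3c(c2)O[C@@H](c2ccc(O)cc2O)[C@@H]3c2cc(O)cc(O)c2)cc1 | target

**Step count and risks**
Total step count: 12. Longest linear sequence: 9 steps (1, 2, 4, 6, 7, 8, 9, 11, 12).

Steps most likely to fail:

1. Step 11 (Proposed new method). What may go wrong: O-benzylation of the phenoxide by the labile 2,4-dimethoxybenzyl sulfonium salt instead of ylide formation, self-condensation of the quinone methide, or poor anti topicity in the ylide addition, which would give the cis ring with the wrong C3 and so a diastereomer that acid cannot correct. The fallback uses a known reaction type, enantioselective rhodium-carbene C–H insertion into an aryl benzyl ether followed by acid epimerisation at C2; it sets out from 18 and comes back at 27. Mitsunobu etherification of 18 with 22 (PPh3, DIAD, THF) should give the 2,4-dimethoxybenzyl ether F1. Addition of 19 should give the diaryl carbinol F2, and MnO2 (or Dess–Martin periodinane) the benzophenone F3. N2H4·H2O with AcOH in hot n-BuOH should give the hydrazone F4, which MnO2 oxidises to the diaryl diazomethane F5. With Rh2(PTAD)4 (whichever enantiomer gives the 3R series) F5 should insert into the ArO–CH2Ar bond to give the cis-dihydrobenzofuran F6. CF3CO2H in CH2Cl2 at 0 °C then epimerises C2 through the 2,4-dimethoxybenzylic cation to the trans ring of 27, C3 being untouched.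

2. Step 6 (Proposed new method). What may go wrong: the same competition between O-benzylation and C-addition, and loss of trans or face selectivity in the first use of the chiral ylide on a quinone methide. The fallback is the same known carbene C–H insertion sequence; it sets out from 4 and comes back at 16. Mitsunobu etherification of 4 with 10 should give the 4-methoxybenzyl ether F7. Addition of 7 should give the carbinol F8, and MnO2 the benzophenone F9. N2H4·H2O with AcOH in hot n-BuOH should give the hydrazone F10, and MnO2 the diazo compound F11. Rh2(PTAD)4 (the enantiomer that delivers the 3R centre) should give the cis-dihydrobenzofuran F12 by insertion into the benzylic ether C–H bond, and CF3CO2H in CH2Cl2 should epimerise C2 to give trans 16.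

3. Step 12. What may go wrong: Lewis-acid ionisation of the very labile C2–O bond next to ring F followed by elimination or intramolecular Friedel–Crafts capture by ring E instead of reclosure, or incomplete cleavage of the hindered C4 methyl ethers. The fallback sets out from 27 and comes back at 28. It replaces electrophilic cleavage by exhaustive nucleophilic demethylation with MeMgI (large excess, ether removed, 150–160 °C melt, then aq NH4Cl). This is SN2 attack at O–CH3 in a basic medium in which the benzylic ethers cannot ionise, and it passes through no new isolated compound.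

**Further compounds**
F1 | step 11 | 2-[(2,4-dimethoxybenzyl)oxy]-6-methoxy-4-{(2R,3R)-4-methoxy-2-(4-methoxyphenyl)-6-[(E)-2-(4-methoxyphenyl)ethenyl]-2,3-dihydro-1-benzofuran-3-yl}benzaldehyde | COc1ccc(/C=C/c2cc(OC)c3c(c2)O[C@@H](c2ccc(OC)cc2)[C@@H]3c2cc(OCc3ccc(OC)cc3OC)c(C=O)c(OC)c2)cc1
F2 | step 11 | diaryl carbinol from F1 and 19 (both carbinol epimers) | COc1ccc(/C=C/c2cc(OC)c3c(c2)O[C@@H](c2ccc(OC)cc2)[C@@H]3c2cc(OCc3ccc(OC)cc3OC)c(C(O)c3cc(OC)cc(OC)c3)c(OC)c2)cc1
F3 | step 11 | (3,5-dimethoxyphenyl) aryl ketone from F2 | COc1ccc(/C=C/c2cc(OC)c3c(c2)O[C@@H](c2ccc(OC)cc2)[C@@H]3c2cc(OCc3ccc(OC)cc3OC)c(C(=O)c3cc(OC)cc(OC)c3)c(OC)c2)cc1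
F4 | step 11 | hydrazone of F3 | COc1ccc(/C=C/c2cc(OC)c3c(c2)O[C@@H](c2ccc(OC)cc2)[C@@H]3c2cc(OCc3ccc(OC)cc3OC)c(C(=NN)c3cc(OC)cc(OC)c3)c(OC)c2)cc1
F5 | step 11 | diaryl diazomethane from F4 | COc1ccc(/C=C/c2cc(OC)c3c(c2)O[C@@H](c2ccc(OC)cc2)[C@@H]3c2cc(OCc3ccc(OC)cc3OC)c(C(=[N+]=[N-])c3cc(OC)cc(OC)c3)c(OC)c2)cc1
F6 | step 11 | (2S,3R)-cis epimer of 27 at C2 of the second dihydrobenzofuran | COc1ccc(/C=C/c2cc(OC)c3c(c2)O[C@@H](c2ccc(OC)cc2)[C@@H]3c2cc(OC)c3c(c2)O[C@H](c2ccc(OC)cc2OC)[C@@H]3c2cc(OC)cc(OC)c2)cc1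
F7 | step 6 | (E)-2-methoxy-6-[(4-methoxybenzyl)oxy]-4-[2-(4-methoxyphenyl)ethenyl]benzaldehyde | O=Cc1c(OCc2ccc(OC)cc2)cc(/C=C/c2ccc(OC)cc2)cc1OC
F8 | step 6 | diaryl carbinol from F7 and 7 (racemic) | N#Cc1c(OC)cc(C(O)c2c(OCc3ccc(OC)cc3)cc(/C=C/c3ccc(OC)cc3)cc2OC)cc1OC
F9 | step 6 | diaryl ketone from F8 | N#Cc1c(OC)cc(C(=O)c2c(OCc3ccc(OC)cc3)cc(/C=C/c3ccc(OC)cc3)cc2OC)cc1OC
F10 | step 6 | hydrazone of F9 | N#Cc1c(OC)cc(C(=NN)c2c(OCc3ccc(OC)cc3)cc(/C=C/c3ccc(OC)cc3)cc2OC)cc1OC
F11 | step 6 | diaryl diazomethane from F10 | N#Cc1c(OC)cc(C(=[N+]=[N-])c2c(OCc3ccc(OC)cc3)cc(/C=C/c3ccc(OC)cc3)cc2OC)cc1OC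
F12 | step 6 | 2,6-dimethoxy-4-{(2S,3R)-4-methoxy-2-(4-methoxyphenyl)-6-[(E)-2-(4-methoxyphenyl)ethenyl]-2,3-dihydro-1-benzofuran-3-yl}benzonitrile (cis) | COc1ccc(/C=C/c2cc(OC)c3c(c2)O[C@H](c2ccc(OC)cc2)[C@@H]3c2cc(OC)c(C#N)c(OC)c2)cc1
F0 | step 12 | none | none
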